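**Remark on the chemistry:** the target has no stereocentre and is achiral. The rings are called A (trihydroxyphenyl end), B (middle) and C (brominated end). Each ring is numbered from its ether carbon, ring B from the carbon bound to the ring A oxygen.

## Analysis of the target

Compound 16 is a linear triaryl bis-ether: three benzene rings joined by two ether oxygens, carrying seven free phenolic hydroxyls and one bromine. No ring is fused and there is no stereocentre, so the problem is one of connectivity and chemoselectivity only. Ring A is a 2,4,6-trihydroxyphenyl group bound through C1. Ring B carries the ring A oxygen at C1, hydroxyls at C3 and C5 and the ring C oxygen at C4. Ring C is a 3,5-dihydroxyphenyl group bound through C1 with bromine at C4. The free heptaphenol is very electron-rich and oxidises readily, so every hydroxyl should stay masked until the last step. The C–Br bond cannot pass through a low-valent nickel or palladium step or a hydrogenolysis. The difficulty lies in the two inner ether carbons, C1 of ring A and C4 of ring B: each is flanked by two oxygenated carbons, so both are electron-rich and di-ortho-substituted, the worst case for substitution or metal-catalysed etherification. The strategy rests on C1 of ring A with its oxygenated neighbours C2 and C6 and the oxygen at C4, which is exactly the substitution pattern around the carboxyl-bearing carbon of 2,4,6-trimethoxybenzoic acid 5.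

## Retrosynthetic reasoning

**16 from 15.** All seven hydroxyls are traced back to methyl ethers in the heptamethyl ether 15. Methyl ethers withstand base, peracid, hydrogenation and hot zerovalent nickel, and one Lewis-acid operation at the end removes them all. The forward step has to cleave seven O–CH3 bonds without touching the two diaryl ether bonds or the C–Br bond.

**15 from 9 and 14.** The B–C ether is cut between the oxygen and C1 of ring C, not between the oxygen and C4 of ring B. C1 of ring C is flanked by two CH groups and can act as an unhindered aryl electrophile, whereas C4 of ring B is buried between two methoxy groups. The oxygen therefore stays on ring B as the hindered phenol 9, and ring C arrives as the diaryliodonium salt 14. This also brings the bromine in after the nickel step. The forward reaction must transfer only the bromodimethoxyphenyl group of 14 to a 2,6-disubstituted phenoxide.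

**14 from 10 through 12 and 11.** The iodonium salt comes from the aryl iodide 12 by oxidation at iodine and capture of an electron-rich auxiliary arene. The iodide comes from the boronate 11, and 11 from 2-bromo-1,3-dimethoxybenzene 10. The carbon to be functionalised in 10 is C5, meta to both methoxy groups and para to bromine. Electrophilic substitution would attack C4 instead, so the C5–B bond is made by a sterically controlled C–H borylation, which selects the only C–H bond with no ortho neighbour.

**9 from 8.** The free hydroxyl at C4 of ring B is traced back to a benzyl ether. It is the only oxygen that must be unmasked before the end, and hydrogenolysis is orthogonal to the methyl ethers. The step is placed before any bromine is present.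

**8 from 7 (key disconnection).** A carbonyl group is inserted retrosynthetically between C1 of ring A and the ether oxygen, turning the congested diaryl ether 8 into the aryl ester 7. The intermolecular bond to the crowded ring A carbon thus becomes an ordinary acylation, and the difficult C–O bond is formed on the metal after the carbonyl group is extruded. The forward reaction has to achieve oxidative addition at the acyl C–O bond, decarbonylation and C–O reductive elimination, in preference to any reaction of the aryl ethers.

**7 from 4 and 5.** The ester is cut at the acyl–oxygen bond into the phenol 4 and the acid 5, activated as its chloride 6. The phenolic oxygen of 4 sits at C1 of ring B between two CH groups, so it is a good nucleophile even toward a di-ortho-substituted aroyl chloride.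

**4 from 1 through 2 and 3.** The oxygen at C1 of ring B replaces the formyl carbon of syringaldehyde 1 by aryl migration to a peracid oxygen, via the formate 3. The aldehyde 1 already holds the two methoxy groups and a distinguishable oxygen at C4, which is benzylated first to give 2.

## Alternatives that were turned down

**Alternative 1:** Ring B would be built from acyclic pieces by cutting C2–C3 and C5–C6. The pieces are the aryloxymalonate A2, carrying ring C, and the 3-aryloxyglutaconate A3, carrying ring A. In the forward key step a base would join the two nucleophilic termini of A3 to the two ester carbons of A2 in a double Claisen condensation, and enolisation would give the dihydroxy diester A1.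
- For it: both congested ether bonds exist before the ring is made, at carbons that are sp3 or enol carbons at that stage. No transition metal is needed and the bromine can be present from the start. On these points it is stronger than the chosen route.
- Against it: the C–H of A2 is the most acidic proton present, and once A2 is enolised its ester carbons are poor electrophiles. The aryloxy group of A3 is a vinylogous leaving group that alkoxide or a carbanion can displace by addition–elimination. A1 still carries two ester groups that must be hydrolysed and decarboxylated before the global demethylation.
- Comparison: the chosen route offers commercial aromatic building blocks, three reliable steps to the key precursor, and no carbon that has to be removed afterwards other than the extruded carbonyl.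

**Alternative 2:** Both ether bonds would be cut at the hindered carbons, C4 of ring B and C1 of ring A, and each formed by carbenoid O–H insertion. In the forward key step Rh2(OAc)4 would decompose the quinone diazide A5. The resulting quinoid carbenoid would insert into the O–H bond of the ring C phenol A6 and aromatise to the phenol A4. A second insertion of A5 into A4 would give the triaryl phenol A7, ready for demethylation.
- For it: it is the shortest plan, it uses one diazide twice, and it runs at mild temperature with a catalyst that tolerates aryl bromide. The attack of oxygen on a planar carbenoid carbon is little affected by the flanking methoxy groups. In step economy it is stronger than the chosen route.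
- Against it: quinoid rhodium carbenoids are strongly electrophilic and arylate electron-rich arenes at carbon. A6 and still more A4 have activated free ring positions, so C–C bond formation would compete with O–H insertion. A5 has to be prepared by diazotisation of the corresponding aminophenol and handled as a diazo compound.
- Comparison: in the chosen route the ether oxygen is already bonded on both sides, as an ester, before the metal acts, so the question of O- against C-arylation does not arise.

**Alternative 3:** Ring A would be built last by cutting C1–C6, C2–C3 and C4–C5. In the forward key step a tertiary amine would convert the aryloxyacetyl chloride A9 into an aryloxyketene. The ketene would add one molecule of ethoxyethyne A10 to give a cyclobutenone. On heating, ring opening to a vinylketene, addition of a second A10 and electrocyclisation would give the phenol A8, a Danheiser-type benzannulation.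
- For it: the most crowded ring is assembled around an existing ether oxygen, no metal is involved and the bromine is tolerated.
- Against it: A9 must be made from the B–C phenol A4, so the hindered B–C ether still has to be formed by an arylation of the kind used in the chosen route. A4 then needs O-alkylation, hydrolysis and chlorination before the key step. The in situ ketene must undergo two regioselective cycloadditions with a volatile, costly alkyne in competition with ketene dimerisation. A8 carries ethyl and methyl ethers and one free hydroxyl.
- Comparison: it is longer and shifts the difficulty without removing it. The chosen route takes ring A intact from the acid 5.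

Key step: step 4

## Route

**Step 1**
Reactants: 1 syringaldehyde (4-hydroxy-3,5-dimethoxybenzaldehyde)
Product: 2 4-(benzyloxy)-3,5-dimethoxybenzaldehyde
Conditions: BnBr, K2CO3, DMF, 60 °C
Reagents that add atoms: benzyl bromide, BrCc1ccccc1
Why: Williamson etherification; the phenol para to the formyl group is acidic and its phenoxide is alkylated at oxygen by the benzylic halide despite the two flanking methoxy groups.

**Step 2**
Reactants: 2 4-(benzyloxy)-3,5-dimethoxybenzaldehyde
Product: 4 4-(benzyloxy)-3,5-dimethoxyphenol, via aryl formate 3 (not isolated)
Conditions: mCPBA, CH2Cl2, rt; then K2CO3, MeOH, rt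
Reagents that add atoms: 3-chloroperoxybenzoic acid (mCPBA), OOC(=O)c1cccc(Cl)c1
Why: Baeyer–Villiger (Dakin-type) oxidation of an electron-rich benzaldehyde; the aryl group with its para alkoxy substituent migrates in preference to hydride, and the resulting formate 3 is methanolysed under mild base. Benzyl and methyl ethers are inert to the peracid.

**Step 3**
Reactants: 4 4-(benzyloxy)-3,5-dimethoxyphenol; 5 2,4,6-trimethoxybenzoic acid
Product: 7 4-(benzyloxy)-3,5-dimethoxyphenyl 2,4,6-trimethoxybenzoate, via 2,4,6-trimethoxybenzoyl chloride 6 (not isolated)
Conditions: 5, (COCl)2, DMF (cat.), CH2Cl2, 0 °C to rt, evaporate; then 4, Et3N, DMAP (cat.), CH2Cl2, 0 °C to rt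
Reagents that add atoms: none
Why: Vilsmeier-type chlorination of the acid, kept cold and short because acid 5 is prone to protodecarboxylation, followed by DMAP-catalysed acylation. The phenolic oxygen of 4 lies between two CH groups and should attack the di-ortho-substituted aroyl chloride without difficulty.

**Step 4**
Reactants: 7 4-(benzyloxy)-3,5-dimethoxyphenyl 2,4,6-trimethoxybenzoate
Product: 8 2-[4-(benzyloxy)-3,5-dimethoxyphenoxy]-1,3,5-trimethoxybenzene
Conditions: Ni(cod)2 (10 mol%), 3,4-bis(dicyclohexylphosphino)thiophene (20 mol%), K3PO4 (1.5 equiv), toluene, 150 °C, sealed tube, argon
Reagents that add atoms: none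
Why: Proposed new method: decarbonylative etherification of aryl arenecarboxylates with Ni(cod)2 and this chelating diphosphine is the closest known reaction type, but it is established for azine carboxylates and electron-poor aroates, not for an electron-rich, di-ortho-substituted benzoate such as 7, so the step extends it to a new substrate class. Zerovalent nickel carrying the electron-rich diphosphine should add oxidatively into the acyl C–O bond of 7 to give an aroyl aryloxide of divalent nickel. The two ortho methoxy groups twist the aroyl group out of conjugation and crowd the metal, which should favour migration of the aryl group to nickel with loss of CO, and one ortho methoxy oxygen can occupy the vacated site and steady the aryl nickel aryloxide. C–O reductive elimination then forms the C1(ring A)–O bond and regenerates zerovalent nickel; electronically this is the weak point, because the trimethoxyphenyl group is electron-rich, and it is driven only by the steric pressure of the two ortho substituents and the bulky chelating ligand. No ring closes and no stereocentre is formed. The selectivity needed is for the acyl C–O bond over the aryl C–O bond of the ester, the five aryl methyl ethers and the benzyl ether. The ester is the only activated C–O bond, chelating dialkylphosphines favour the acyl side of aryl aroates, and without a hydride source or an aryl halide the ether bonds have no productive pathway. K3PO4 is kept as the base of the parent reaction.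

**Step 5**
Reactants: 8 2-[4-(benzyloxy)-3,5-dimethoxyphenoxy]-1,3,5-trimethoxybenzene
Product: 9 2,6-dimethoxy-4-(2,4,6-trimethoxyphenoxy)phenol
Conditions: H2 (1 atm), Pd/C, EtOAc/MeOH, rt
Reagents that add atoms: none
Why: Hydrogenolysis of a benzyl aryl ether over palladium on carbon; the diaryl ether and the aryl methyl ethers are inert and no halogen is present yet.

**Step 6**
Reactants: 10 2-bromo-1,3-dimethoxybenzene
Product: 11 2-(4-bromo-3,5-dimethoxyphenyl)-4,4,5,5-tetramethyl-1,3,2-dioxaborolane
Conditions: B2pin2 (1.0 equiv), [Ir(OMe)(cod)]2 (1.5 mol%), 4,4'-di-tert-butyl-2,2'-bipyridine (3 mol%), THF, 80 °C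
Reagents that add atoms: bis(pinacolato)diboron, CC1(C)OB(OC1(C)C)B1OC(C)(C)C(C)(C)O1
Why: Iridium-catalysed C–H borylation under steric control; of the three C–H bonds of 10 only C5 has no ortho substituent, so boron should enter para to bromine, where electrophilic substitution would not go. The C–Br bond is tolerated by the iridium boryl catalyst.

**Step 7**
Reactants: 11 2-(4-bromo-3,5-dimethoxyphenyl)-4,4,5,5-tetramethyl-1,3,2-dioxaborolane
Product: 12 2-bromo-5-iodo-1,3-dimethoxybenzene
Conditions: CuI (10 mol%), 1,10-phenanthroline (20 mol%), KI (1.5 equiv), MeOH/H2O, air, 80 °C
Reagents that add atoms: potassium iodide, [K+].[I-]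
Why: Copper-mediated aerobic ipso-iododeboronation; boron-to-copper transmetallation and C–I bond formation occur only at the boron-bearing carbon, whereas an electrophilic iodinating agent would attack the positions ortho and para to the methoxy groups.

**Step 8**
Reactants: 12 2-bromo-5-iodo-1,3-dimethoxybenzene
Product: 14 (4-bromo-3,5-dimethoxyphenyl)(2,4,6-trimethoxyphenyl)iodonium tosylate, via hydroxy(tosyloxy)iodoarene 13 (not isolated)
Conditions: mCPBA, TsOH·H2O, MeCN, 40–55 °C; then 1,3,5-trimethoxybenzene, rt; Et2O trituration
Reagents that add atoms: 1,3,5-trimethoxybenzene, COc1cc(OC)cc(OC)c1; 4-methylbenzenesulfonic acid (as monohydrate), Cc1ccc(S(=O)(=O)O)cc1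
Why: One-pot synthesis of an unsymmetrical diaryliodonium salt from an aryl iodide; peracid and sulfonic acid oxidise iodine to the trivalent hydroxy(tosyloxy) species 13, which is captured by the very nucleophilic trimethoxybenzene in an electrophilic aromatic substitution.

**Step 9**
Reactants: 9 2,6-dimethoxy-4-(2,4,6-trimethoxyphenoxy)phenol; 14 (4-bromo-3,5-dimethoxyphenyl)(2,4,6-trimethoxyphenyl)iodonium tosylate
Product: 15 2-bromo-5-[2,6-dimethoxy-4-(2,4,6-trimethoxyphenoxy)phenoxy]-1,3-dimethoxybenzene
Conditions: t-BuOK (1.0 equiv), THF, 0 °C; then 14, 40 °C
Reagents that add atoms: none
Why: Metal-free O-arylation of a phenoxide with a diaryliodonium salt by ligand exchange at iodine and ligand coupling; the strongly electron-rich trimethoxyphenyl group stays on iodine, so the bromodimethoxyphenyl group, whose ipso carbon is unhindered and made electron-poorer by the para bromine and two meta methoxy groups, should be transferred. The method accepts 2,6-disubstituted phenols and leaves the C–Br bond untouched; only one equivalent of base is used, to avoid deprotonation next to the iodonium centre.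

**Step 10**
Reactants: 15 2-bromo-5-[2,6-dimethoxy-4-(2,4,6-trimethoxyphenoxy)phenoxy]-1,3-dimethoxybenzene
Product: 16 2-[4-(4-bromo-3,5-dihydroxyphenoxy)-3,5-dihydroxyphenoxy]benzene-1,3,5-triol
Conditions: BBr3 (excess), CH2Cl2, −78 °C to rt, argon; ice/H2O quench
Reagents that add atoms: none
Why: Lewis-acid cleavage of aryl methyl ethers; boron coordinates each methoxy oxygen and bromide attacks the methyl carbon, while diaryl ether and aryl bromide bonds are not attacked. The quench is aqueous and cold, not methanolic, to avoid acid-catalysed ether exchange on the phloroglucinol-type rings.

## Compound list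

1 | syringaldehyde (4-hydroxy-3,5-dimethoxybenzaldehyde) | COc1cc(C=O)cc(OC)c1O | starting material
2 | 4-(benzyloxy)-3,5-dimethoxybenzaldehyde | COc1cc(C=O)cc(OC)c1OCc1ccccc1 | intermediate
3 | 4-(benzyloxy)-3,5-dimethoxyphenyl formate | COc1cc(OC=O)cc(OC)c1OCc1ccccc1 | intermediate (not isolated)
4 | 4-(benzyloxy)-3,5-dimethoxyphenol | COc1cc(O)cc(OC)c1OCc1ccccc1 | intermediate
5 | 2,4,6-trimethoxybenzoic acid | COc1cc(OC)c(C(=O)O)c(OC)c1 | starting material
6 | 2,4,6-trimethoxybenzoyl chloride | COc1cc(OC)c(C(=O)Cl)c(OC)c1 | intermediate (not isolated)
7 | 4-(benzyloxy)-3,5-dimethoxyphenyl 2,4,6-trimethoxybenzoate | COc1cc(OC)c(C(=O)Oc2cc(OC)c(OCc3ccccc3)c(OC)c2)c(OC)c1 | intermediate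
8 | 2-[4-(benzyloxy)-3,5-dimethoxyphenoxy]-1,3,5-trimethoxybenzene | COc1cc(OC)c(Oc2cc(OC)c(OCc3ccccc3)c(OC)c2)c(OC)c1 | intermediate
9 | 2,6-dimethoxy-4-(2,4,6-trimethoxyphenoxy)phenol | COc1cc(OC)c(Oc2cc(OC)c(O)c(OC)c2)c(OC)c1 | intermediate
10 | 2-bromo-1,3-dimethoxybenzene | COc1cccc(OC)c1Br | starting material
11 | 2-(4-bromo-3,5-dimethoxyphenyl)-4,4,5,5-tetramethyl-1,3,2-dioxaborolane | COc1cc(B2OC(C)(C)C(C)(C)O2)cc(OC)c1Br | intermediate
12 | 2-bromo-5-iodo-1,3-dimethoxybenzene | COc1cc(I)cc(OC)c1Br | intermediate
13 | 2-bromo-5-[hydroxy(tosyloxy)iodo]-1,3-dimethoxybenzene | COc1cc(I(O)OS(=O)(=O)c2ccc(C)cc2)cc(OC)c1Br | intermediate (not isolated)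
14 | (4-bromo-3,5-dimethoxyphenyl)(2,4,6-trimethoxyphenyl)iodonium 4-methylbenzenesulfonate | COc1cc([I+]c2c(OC)cc(OC)cc2OC)cc(OC)c1Br.Cc1ccc(S(=O)(=O)[O-])cc1 | intermediate
15 | 2-bromo-5-[2,6-dimethoxy-4-(2,4,6-trimethoxyphenoxy)phenoxy]-1,3-dimethoxybenzene | COc1cc(OC)c(Oc2cc(OC)c(Oc3cc(OC)c(Br)c(OC)c3)c(OC)c2)c(OC)c1 | intermediate
16 | 2-[4-(4-bromo-3,5-dihydroxyphenoxy)-3,5-dihydroxyphenoxy]benzene-1,3,5-triol | Oc1cc(O)c(Oc2cc(O)c(Oc3cc(O)c(Br)c(O)c3)c(O)c2)c(O)c1 | target

## Step count and risk

Total: 10 steps. Longest linear sequence: 7 steps (steps 1, 2, 3, 4, 5, 9, 10). The ring C branch (steps 6, 7, 8) joins at step 9.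

**Step 4 (key step, proposed new method).** The catalytic cycle is most likely to stall after decarbonylation, because C–O reductive elimination from an electron-rich aryl on divalent nickel is slow. The aryl nickel aryloxide would then be lost to protonation, or the catalyst would be tied up by CO. Oxidative addition at the aryl C–O bond of the hindered ester, or at the benzylic C–O bond, could also divert the catalyst. Fallback with known chemistry: set out from phenol 4 and make the A–B ether by a copper-catalysed Ullmann coupling with commercial 2-iodo-1,3,5-trimethoxybenzene (COc1cc(OC)c(I)c(OC)c1), using CuI, picolinic acid, K3PO4, DMSO at about 100 °C. This is the classical way to aryl ethers of this class and returns to the route at compound 8.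

**Step 8.** Before the trimethoxybenzene is added, the trivalent iodine species 13 may arylate unoxidised iodide 12 at a ring carbon activated by the methoxy groups, or the ring may be over-oxidised. Fallback: avoid trivalent iodine altogether. Set out from boronate 11, cleave the pinacol ester with NaIO4 and NH4OAc in aqueous acetone to (4-bromo-3,5-dimethoxyphenyl)boronic acid F1, and couple F1 with phenol 9 in a Chan–Lam–Evans etherification (Cu(OAc)2, pyridine, 4 Å molecular sieves, CH2Cl2, air, rt). This reaction tolerates aryl bromides and ortho-disubstituted phenols and returns to the route at compound 15.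

**Step 9.** The hydrogens next to the iodonium centre are acidified by the adjacent methoxy groups, so deprotonation and an aryne pathway could scramble the position of the new ether bond. The electron-rich phenoxide of 9 could also be oxidised by single-electron transfer instead of being arylated. Fallback: set out from phenol 9 and iodide 12 and form the ether by a copper-catalysed Ullmann coupling (CuI, picolinic acid, K3PO4, DMSO, 90 °C). The C–I bond should react well before the C–Br bond, which is shielded by two methoxy groups. The fallback returns at compound 15.

**Step 10.** Cleavage of seven ethers may stop short and leave partly methylated polyphenols that are hard to separate. The free heptaphenol may oxidise during isolation. Prolonged contact with aqueous HBr could promote ether exchange or loss of bromine from the activated ring C. Fallback: set out from 15, demethylate as before, and acetylate the crude product directly (Ac2O, pyridine) to 2-{4-[3,5-bis(acetyloxy)-4-bromophenoxy]-3,5-bis(acetyloxy)phenoxy}benzene-1,3,5-triyl triacetate F2. F2 is stable and can be purified by chromatography or crystallisation. The acetates are then removed with hydrazine hydrate in THF/MeOH at 0 °C under argon, returning to the route at compound 16.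

## Further compounds

F0 | step 4 | none | none
F1 | step 8 | (4-bromo-3,5-dimethoxyphenyl)boronic acid | COc1cc(B(O)O)cc(OC)c1Br
F0 | step 9 | none | none
F2 | step 10 | 2-{4-[3,5-bis(acetyloxy)-4-bromophenoxy]-3,5-bis(acetyloxy)phenoxy}benzene-1,3,5-triyl triacetate | CC(=O)Oc1cc(OC(C)=O)c(Oc2cc(OC(C)=O)c(Oc3cc(OC(C)=O)c(Br)c(OC(C)=O)c3)c(OC(C)=O)c2)c(OC(C)=O)c1
A1 | alternative 1 | dimethyl 5-(4-bromo-3,5-dimethoxyphenoxy)-4,6-dihydroxy-2-(2,4,6-trimethoxyphenoxy)benzene-1,3-dicarboxylate | COC(=O)c1c(O)c(Oc2cc(OC)c(Br)c(OC)c2)c(O)c(C(=O)OC)c1Oc1c(OC)cc(OC)cc1OC
A2 | alternative 1 | dimethyl 2-(4-bromo-3,5-dimethoxyphenoxy)propanedioate | COC(=O)C(Oc1cc(OC)c(Br)c(OC)c1)C(=O)OC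
A3 | alternative 1 | dimethyl (2E)-3-(2,4,6-trimethoxyphenoxy)pent-2-enedioate | COC(=O)/C=C(\CC(=O)OC)Oc1c(OC)cc(OC)cc1OC
A4 | alternative 2 | 4-(4-bromo-3,5-dimethoxyphenoxy)-3,5-dimethoxyphenol | COc1cc(O)cc(OC)c1Oc1cc(OC)c(Br)c(OC)c1
A5 | alternative 2 | 4-diazo-3,5-dimethoxycyclohexa-2,5-dien-1-one | COC1=CC(=O)C=C(OC)C1=[N+]=[N-]
A6 | alternative 2 | 4-bromo-3,5-dimethoxyphenol | COc1cc(O)cc(OC)c1Br
A7 | alternative 2 | 4-[4-(4-bromo-3,5-dimethoxyphenoxy)-3,5-dimethoxyphenoxy]-3,5-dimethoxyphenol | COc1cc(O)cc(OC)c1Oc1cc(OC)c(Oc2cc(OC)c(Br)c(OC)c2)c(OC)c1
A8 | alternative 3 | 2-[4-(4-bromo-3,5-dimethoxyphenoxy)-3,5-dimethoxyphenoxy]-3,5-diethoxyphenol | CCOc1cc(O)c(Oc2cc(OC)c(Oc3cc(OC)c(Br)c(OC)c3)c(OC)c2)c(OCC)c1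
A9 | alternative 3 | [4-(4-bromo-3,5-dimethoxyphenoxy)-3,5-dimethoxyphenoxy]acetyl chloride | O=C(Cl)COc1cc(OC)c(Oc2cc(OC)c(Br)c(OC)c2)c(OC)c1
A10 | alternative 3 | ethoxyethyne | CCOC#C
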